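**Plan**
- Numbering (elemane): ring C5–C6–C7–C8–C9–C10; vinyl C1=C2 and C14H2OAc on C10; C4(=C3H2)–C15HO on C5; lactone O6–C12(=O)–C11(=C13H2)–C7; ester on O8. β is the face of C14.
- Retrosynthesis: remove the O8 acyl group, the C14 acetate, the C15 oxidation and the one-carbon units C13, C3 and C15. Then cut ring bonds C9–C10 and C5–C6 together. This leaves a 1,3-disilyloxy diene C6=C7–C8=C9 (carrying C11–C12) and a 4-substituted butenolide (C5=C10, C4, C14) whose side chain is C1–C2 as a 2-bromo-1-hydroxyethyl group.
- Enabling feature: on the cyclohexane the C8 oxygen and the C10 substituent C1 are 1,3-related (C8–C9–C10). A disposable O8–Si–O–C1 bridge therefore holds the diene over the butenolide C5=C10 bond so that only the C9–C10/C5–C6 mode can close, although C10 becomes quaternary.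
- Forward: two small building blocks → silyl acetal → cyclohexane ring (the only carbocycle, step 6) → butanolide opened to isopropenyl and C14–OH → zinc cuts the bridge and makes the vinyl group → acid closes the 6,12-lactone → C8 reduction, acylations, C13 methylene, C15 oxidation.
- Stereochemistry: one CBS-set carbinol centre (C1) on the tether fixes the π-face and hence C10, C5 and C6 (alkene geometries plus tether-enforced endo/exo). C7 comes from axial protonation and C8 from hydride delivery by the axial C14–OH. C1 is destroyed when the vinyl group forms.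

Key step: step 6

Remark: compounds 1, 2, 6 and 25 are taken as purchasable. The sense of facial control in step 6 rests on a transition-state model; should it prove opposite, the (S)-bromohydrin (from the other CBS catalyst) would be used.

**Step 1**
Reactants: 1 4-bromofuran-2(5H)-one; 2 tributyl(1-ethoxyvinyl)stannane
Product: 4 4-(2-bromoacetyl)furan-2(5H)-one, via ethoxyvinyl butenolide 3 (not isolated)
Conditions: PdCl2(PPh3)2 (3 mol %), 1,4-dioxane, 90 °C; then NBS, THF–H2O (4:1), 0 °C
Reagents that add atoms: N-bromosuccinimide (BrN1C(=O)CCC1=O); water (O)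
Why: Stille coupling at the vinylogous acyl bromide, then bromination–hydrolysis of the enol ether (NBS attacks the ethoxyvinyl group, water releases the ketone) should give the bromomethyl ketone in one flask; no stereocentre is formed.

**Step 2**
Reactants: 4 4-(2-bromoacetyl)furan-2(5H)-one
Product: 5 4-[(1R)-2-bromo-1-hydroxyethyl]furan-2(5H)-one
Conditions: (R)-2-methyl-CBS-oxazaborolidine (0.2 equiv), catecholborane, toluene–CH2Cl2, −78 °C
Reagents that add atoms: none
Why: Corey–Bakshi–Shibata reduction in which the planar butenolide ring is the large and CH2Br the small ketone substituent, so the (R)-catalyst should give the (R)-bromohydrin (C1), catecholborane at −78 °C sparing the conjugated lactone.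

**Step 3**
Reactants: 6 tert-butyl 4-oxobutanoate
Product: 9 tert-butyl 3-formyl-4-oxopentanoate (enol form), via enamine 7 (not isolated), via acyl enaminone 8 (not isolated)
Conditions: morpholine, K2CO3, toluene, 0 °C → rt; then AcCl, Et3N, CH2Cl2, 0 °C → rt; then 1 M aq. HCl–THF, 0 °C
Reagents that add atoms: acetyl chloride (CC(Cl)=O); water (O)
Why: Stork enamine acylation: the aldehyde enamine is C-acylated at what becomes C7, and mild hydrolysis of the vinylogous amide releases the 2-acyl aldehyde as its chelated enol; no stereocentre.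

**Step 4**
Reactants: 9 tert-butyl 3-formyl-4-oxopentanoate
Product: 10 tert-butyl (3E)-3-acetyl-4-[(tert-butyldimethylsilyl)oxy]but-3-enoate
Conditions: TBSCl, Et3N, DMAP (cat.), CH2Cl2, 0 °C → rt
Reagents that add atoms: tert-butyldimethylsilyl chloride (CC(C)(C)[Si](C)(C)Cl)
Why: O-silylation of the hydroxymethylene enol at the less hindered formyl oxygen, the push–pull alkene settling in the E form (silyloxy anti to acetyl), which later places O6 on the outside of the diene.

**Step 5**
Reactants: 10 silyloxymethylene ketone; 5 (R)-bromohydrin butenolide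
Product: 12 diene–butenolide diisopropylsilyl acetal, via enol silyl triflate 11 (not isolated)
Conditions: iPr2Si(OTf)2 (1.05 equiv), Et3N (1.1 equiv), CH2Cl2, −78 °C; then 5, 2,6-lutidine, −78 → 0 °C
Reagents that add atoms: diisopropylsilyl bis(trifluoromethanesulfonate) (CC(C)[Si](C(C)C)(OS(=O)(=O)C(F)(F)F)OS(=O)(=O)C(F)(F)F)
Why: Soft enolisation (silyl triflate/amine) of the methyl ketone, its only enolisable position, gives the 2-silyloxy diene still bearing one Si–OTf bond, which the secondary alcohol of 5 displaces (silyl ether formation); the hindered weak base of the second stage should not turn the butenolide into a silyloxyfuran, and C1 is untouched.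

**Step 6**
Reactants: 12 diene–butenolide diisopropylsilyl acetal
Product: 13 bridged cycloadduct (cyclohex-7-ene with the O8–Si–O–C1 bridge on the α face, 6α-OTBS, cis-fused C14–O–C4(=O) butanolide on the β face)
Conditions: toluene (0.005 M), BHT (cat.), Et3N (trace), 140 °C, sealed tube
Reagents that add atoms: none
Why: A concerted thermal [4+2] cycloaddition joins the 1,3-disilyloxy diene C6=C7–C8=C9 to the butenolide C5=C10 bond; the closest known type is the type 2 intramolecular Diels–Alder reaction of 2-silyloxy dienes through a disposable silyl acetal tether. The cyclohexene closes by forming C9–C10 and C5–C6, and because the tether joins the internal diene carbon C8 to dienophile carbon C10 only this connectivity is possible, the seven-membered ring C8–O–Si–O–C1–C10–C9 closing at the same time as a bridge with a bridgehead enol ether. C10 and C5 follow from suprafacial addition to the ring-locked alkene (C14 and C4 cis), and C6 from the E-silyloxy group, which ends cis to C1 because the tether must lie endo and the butanolide exo. The absolute sense comes from C1: in the tethered transition state one C1 substituent points over C9 and only hydrogen fits there, so the CH2Br group of the (R)-carbinol turns outward and one face of the butenolide is presented. The step needs regio-, endo/exo- and facial selectivity, secured by the tether position, the tether length and the C1 centre respectively, nucleophilic C9 also being matched electronically to the lactone β-carbon C10.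

**Step 7**
Reactants: 13 bridged cycloadduct
Product: 14 methyl lactol (C4 hemiketal, both anomers)
Conditions: MeLi (1.2 equiv), THF, −78 °C; NH4Cl (aq) at −78 °C
Reagents that add atoms: methyllithium ([Li]C)
Why: Mono-addition of methyllithium to the γ-lactone (the tetrahedral lithium lactolate does not collapse at −78 °C), the tert-butyl ester and the hindered silyl acetal reacting more slowly; the anomeric centre is inconsequential and the methyl becomes C15.

**Step 8**
Reactants: 14 methyl lactol
Product: 15 C5 methyl ketone with C14–OTBS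
Conditions: TBSCl, imidazole, DMF, rt
Reagents that add atoms: tert-butyldimethylsilyl chloride (CC(C)(C)[Si](C)(C)Cl)
Why: Ring–chain tautomerism of the lactol lets the primary C14 hydroxyl of the open hydroxy ketone be silylated, which drains the equilibrium to the methyl ketone and removes an alkoxide that could attack the silyl acetal in the basic steps that follow; no stereocentre changes.

**Step 9**
Reactants: 15 methyl ketone
Product: 16 isopropenyl compound
Conditions: Ph3PCH3Br (3.0 equiv), KOtBu (2.8 equiv), THF, 0 °C → rt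
Reagents that add atoms: methyltriphenylphosphonium bromide (C[P+](c1ccccc1)(c1ccccc1)c1ccccc1.[Br-])
Why: Wittig methylenation of the methyl ketone gives the isopropenyl group (C3), the hindered tertiary C5–H not being enolised by the ylide, so C5 keeps its configuration.

**Step 10**
Reactants: 16 isopropenyl compound
Product: 17 Mannich base (C11–CH2NMe2, both C11 epimers)
Conditions: LiN(iPr)2, THF, −78 °C; then CH2=NMe2+ I−, −78 → 0 °C
Reagents that add atoms: N,N-dimethylmethyleneiminium iodide (C=[N+](C)C.[I-])
Why: Mannich reaction of the tert-butyl ester lithium enolate (the only acidic C–H left) with Eschenmoser's salt installs C13 as a masked methylene that cannot isomerise into conjugation while C8 is still a ketone; the C11 epimers are of no consequence.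

**Step 11**
Reactants: 17 Mannich base
Product: 20 14-hydroxy-8-oxo amino lactone (trans-fused 6α,12-olide), via vinyl silanol 18 (not isolated), via hydroxy amino acid 19 (not isolated)
Conditions: Zn dust (activated), NaI (cat.), EtOH–THF, 65 °C; filter; then TFA–H2O (9:1)/CH2Cl2, 0 °C → rt; evaporate from toluene; NaHCO3 work-up
Reagents that add atoms: none
Why: Zinc insertion into the C–Br bond and expulsion of the β-silyloxy group (Boord-type reductive β-elimination) should cut the tether and create the C1=C2 vinyl group; aqueous acid then hydrolyses the silyl enol ether with axial protonation at C7 from the α face (side chain equatorial, trans to O6), removes both TBS groups and the tert-butyl ester, and closes the trans-fused lactone (acid-catalysed lactonisation), cold and brief exposure being meant to spare the isopropenyl group.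

**Step 12**
Reactants: 20 keto amino lactone
Product: 21 8α,14-diol
Conditions: Me4NBH(OAc)3, MeCN–AcOH (1:1), −30 °C
Reagents that add atoms: none
Why: Hydroxyl-directed reduction of the Evans–Saksena type: the axial C14 hydroxyl, 1,3-diaxial to the C8 carbonyl, exchanges onto boron and delivers hydride to the β face, which should give the equatorial 8α-alcohol, the opposite of what an external hydride (blocked on that face by C14) would give.

**Step 13**
Reactants: 21 8α,14-diol
Product: 22 14-acetate
Conditions: AcCl (1.05 equiv), 2,4,6-collidine, CH2Cl2, −78 °C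
Reagents that add atoms: acetyl chloride (CC(Cl)=O)
Why: Kinetic acetylation: the primary C14 hydroxyl should react faster than the secondary C8 hydroxyl next to the ring fusion.

**Step 14**
Reactants: 22 14-acetate amino lactone
Product: 24 14-acetoxy-8α-hydroxyelema-1,3,11(13)-trien-12,6α-olide, via methiodide 23 (not isolated)
Conditions: MeI, MeOH, rt; then NaHCO3 (aq), CH2Cl2, rt
Reagents that add atoms: none
Why: Exhaustive N-methylation and base-induced β-elimination of trimethylamine (E1cB, Hofmann-type) unmask the α-methylene lactone now that the C8 ketone is gone.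

**Step 15**
Reactants: 25 ethyl 2-(hydroxymethyl)acrylate
Product: 26 ethyl 2-{[(tert-butyldimethylsilyl)oxy]methyl}acrylate
Conditions: TBSCl, imidazole, CH2Cl2, 0 °C → rt
Reagents that add atoms: tert-butyldimethylsilyl chloride (CC(C)(C)[Si](C)(C)Cl)
Why: Standard silyl protection of the primary allylic alcohol.

**Step 16**
Reactants: 26 silyl ether ester
Product: 27 2-{[(tert-butyldimethylsilyl)oxy]methyl}acrylic acid
Conditions: LiOH, THF–H2O, 0 °C; then 1 M HCl to pH 3
Reagents that add atoms: lithium hydroxide ([Li+].[OH-])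
Why: Saponification of the ethyl ester, the silyl ether being stable to LiOH at 0 °C.

**Step 17**
Reactants: 24 8α-alcohol; 27 silyloxymethyl acrylic acid
Product: 28 8α-ester (side-chain OTBS)
Conditions: EDC·HCl, DMAP, CH2Cl2, 0 °C → rt
Reagents that add atoms: none
Why: Steglich esterification of the secondary alcohol with retention at C8.

**Step 18**
Reactants: 28 8α-ester
Product: 30 15-aldehyde (side-chain OTBS), via allylic alcohol 29 (not isolated)
Conditions: SeO2 (0.5 equiv), tBuOOH, CH2Cl2, rt; then Dess–Martin periodinane, NaHCO3, CH2Cl2, 0 °C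
Reagents that add atoms: tert-butyl hydroperoxide (CC(C)(C)OO), its oxygen passing through selenium dioxide (O=[Se]=O)
Why: Riley allylic oxidation (ene reaction then [2,3]-sigmatropic shift) should act only on the isopropenyl group, the one electron-rich alkene with allylic hydrogens, and at its methyl rather than the C5 methine; Dess–Martin oxidation then gives the enal while the silyl ether shields the other allylic alcohol.

**Step 19**
Reactants: 30 15-aldehyde silyl ether
Product: 31 CNP0185525.1
Conditions: HF·pyridine, pyridine, THF, 0 °C → rt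
Reagents that add atoms: none
Why: Desilylation of the primary silyl ether under buffered, mildly acidic conditions that should leave the acetate, the enal and both Michael acceptors untouched.

**Compound list**
1 | 4-bromofuran-2(5H)-one | O=C1C=C(Br)CO1 | starting material
2 | tributyl(1-ethoxyvinyl)stannane | CCCC[Sn](CCCC)(CCCC)C(=C)OCC | starting material
3 | 4-(1-ethoxyvinyl)furan-2(5H)-one | C=C(OCC)C1=CC(=O)OC1 | intermediate
4 | 4-(2-bromoacetyl)furan-2(5H)-one | O=C(CBr)C1=CC(=O)OC1 | intermediate
5 | 4-[(1R)-2-bromo-1-hydroxyethyl]furan-2(5H)-one | BrC[C@H](O)C1=CC(=O)OC1 | intermediate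
6 | tert-butyl 4-oxobutanoate | O=CCCC(=O)OC(C)(C)C | starting material
7 | tert-butyl (3E)-4-(morpholin-4-yl)but-3-enoate | O=C(C/C=C/N1CCOCC1)OC(C)(C)C | intermediate
8 | tert-butyl 3-acetyl-4-(morpholin-4-yl)but-3-enoate | CC(=O)C(CC(=O)OC(C)(C)C)=CN1CCOCC1 | intermediate
9 | tert-butyl 3-formyl-4-oxopentanoate (hydroxymethylene enol) | CC(=O)C(C=O)CC(=O)OC(C)(C)C | intermediate
10 | tert-butyl (3E)-3-acetyl-4-[(tert-butyldimethylsilyl)oxy]but-3-enoate | CC(=O)/C(CC(=O)OC(C)(C)C)=C/O[Si](C)(C)C(C)(C)C | intermediate
11 | enol silyl triflate of 10 (O8–Si(iPr)2–OTf; E-silyloxy diene) | C=C(O[Si](C(C)C)(C(C)C)OS(=O)(=O)C(F)(F)F)/C(CC(=O)OC(C)(C)C)=C/O[Si](C)(C)C(C)(C)C | intermediate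
12 | diisopropylsilyl acetal joining O8 of the diene to O1 of the (R)-bromohydrin butenolide | C=C(O[Si](C(C)C)(C(C)C)O[C@@H](CBr)C1=CC(=O)OC1)/C(CC(=O)OC(C)(C)C)=C/O[Si](C)(C)C(C)(C)C | intermediate
13 | bridged cycloadduct: cyclohex-7-ene, O8–Si(iPr)2–O–C1 bridge (α), 6α-OTBS, C7–CH2CO2tBu, cis-fused 14,4-butanolide (β), C1 (R) bearing CH2Br | BrC[C@@H]1O[Si](C(C)C)(C(C)C)OC2=C(CC(=O)OC(C)(C)C)[C@H](O[Si](C)(C)C(C)(C)C)[C@H]3C(=O)OC[C@]13C2 | intermediate
14 | methyl lactol of 13 (C4 hemiketal) | BrC[C@@H]1O[Si](C(C)C)(C(C)C)OC2=C(CC(=O)OC(C)(C)C)[C@H](O[Si](C)(C)C(C)(C)C)[C@H]3C(C)(O)OC[C@]13C2 | intermediate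
15 | bridged 5β-acetyl compound with 10β-CH2OTBS | BrC[C@@H]1O[Si](C(C)C)(C(C)C)OC2=C(CC(=O)OC(C)(C)C)[C@H](O[Si](C)(C)C(C)(C)C)[C@@H](C(C)=O)[C@@]1(CO[Si](C)(C)C(C)(C)C)C2 | intermediate
16 | bridged 5β-isopropenyl compound | BrC[C@@H]1O[Si](C(C)C)(C(C)C)OC2=C(CC(=O)OC(C)(C)C)[C@H](O[Si](C)(C)C(C)(C)C)[C@@H](C(C)=C)[C@@]1(CO[Si](C)(C)C(C)(C)C)C2 | intermediate
17 | bridged Mannich base (C11–CH2NMe2, tert-butyl ester) | BrC[C@@H]1O[Si](C(C)C)(C(C)C)OC2=C(C(CN(C)C)C(=O)OC(C)(C)C)[C@H](O[Si](C)(C)C(C)(C)C)[C@@H](C(C)=C)[C@@]1(CO[Si](C)(C)C(C)(C)C)C2 | intermediate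
18 | 10α-vinyl compound with O8–Si(iPr)2OH enol ether | C=C[C@]1(CO[Si](C)(C)C(C)(C)C)CC(O[Si](O)(C(C)C)C(C)C)=C(C(CN(C)C)C(=O)OC(C)(C)C)[C@H](O[Si](C)(C)C(C)(C)C)[C@H]1C(C)=C | intermediate
19 | 6α,14-dihydroxy-8-oxo amino acid (7β side chain) | C=C[C@]1(CO)CC(=O)[C@@H](C(CN(C)C)C(=O)O)[C@H](O)[C@H]1C(C)=C | intermediate
20 | 13-(dimethylamino)-14-hydroxy-8-oxoelema-1,3-dien-12,6α-olide (5αH, 7αH, 10β-CH2OH) | C=C[C@]1(CO)CC(=O)[C@H]2C(CN(C)C)C(=O)O[C@@H]2[C@H]1C(C)=C | intermediate
21 | 13-(dimethylamino)-8α,14-dihydroxyelema-1,3-dien-12,6α-olide | C=C[C@]1(CO)C[C@H](O)[C@H]2C(CN(C)C)C(=O)O[C@@H]2[C@H]1C(C)=C | intermediate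
22 | 14-acetoxy-13-(dimethylamino)-8α-hydroxyelema-1,3-dien-12,6α-olide | C=C[C@]1(COC(C)=O)C[C@H](O)[C@H]2C(CN(C)C)C(=O)O[C@@H]2[C@H]1C(C)=C | intermediate
23 | methiodide of 22 | C=C[C@]1(COC(C)=O)C[C@H](O)[C@H]2C(C[N+](C)(C)C)C(=O)O[C@@H]2[C@H]1C(C)=C.[I-] | intermediate
24 | 14-acetoxy-8α-hydroxyelema-1,3,11(13)-trien-12,6α-olide | C=C[C@]1(COC(C)=O)C[C@H](O)[C@H]2C(=C)C(=O)O[C@@H]2[C@H]1C(C)=C | intermediate
25 | ethyl 2-(hydroxymethyl)acrylate | C=C(CO)C(=O)OCC | starting material
26 | ethyl 2-{[(tert-butyldimethylsilyl)oxy]methyl}acrylate | C=C(CO[Si](C)(C)C(C)(C)C)C(=O)OCC | intermediate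
27 | 2-{[(tert-butyldimethylsilyl)oxy]methyl}acrylic acid | C=C(CO[Si](C)(C)C(C)(C)C)C(=O)O | intermediate
28 | 8α-O-[2-(silyloxymethyl)acryloyl] derivative of 24 | C=C[C@]1(COC(C)=O)C[C@H](OC(=O)C(=C)CO[Si](C)(C)C(C)(C)C)[C@H]2C(=C)C(=O)O[C@@H]2[C@H]1C(C)=C | intermediate
29 | 15-hydroxy derivative of 28 | C=C[C@]1(COC(C)=O)C[C@H](OC(=O)C(=C)CO[Si](C)(C)C(C)(C)C)[C@H]2C(=C)C(=O)O[C@@H]2[C@H]1C(=C)CO | intermediate
30 | 15-oxo derivative of 28 | C=C[C@]1(COC(C)=O)C[C@H](OC(=O)C(=C)CO[Si](C)(C)C(C)(C)C)[C@H]2C(=C)C(=O)O[C@@H]2[C@H]1C(=C)C=O | intermediate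
31 | CNP0185525.1 | C=C[C@]1(COC(C)=O)C[C@H](OC(=O)C(=C)CO)[C@H]2C(=C)C(=O)O[C@@H]2[C@H]1C(=C)C=O | target

**Count**
Total steps: 19. Longest linear sequence: 15 (steps 3–14 and 17–19; the route through steps 1, 2, 5–14, 17–19 is equally long).

**Steps most likely to fail**

Step 6. The trisubstituted butenolide may be too poor a dienophile, so that desilylation or polymerisation of the disilyloxy diene at 140 °C outruns the cycloaddition. The fallback makes the dienophile more reactive by opening the lactone before the cycloaddition. It sets out from 5 (with 10) and returns at 15. Bromohydrin 5 is treated with MeLi (2.1 equiv, THF, −78 °C) to give the methyl lactol F1. F1 is silylated at once at the primary hydroxyl of its open form (TBSCl, imidazole, DMF, 0 °C, base-washed glassware to suppress dehydration to a furan) to give the enone alcohol F2, with acetyl cis to CH2OTBS. F2 is joined to the enol silyl triflate 11 as in step 5 to give the silyl acetal F3. Its type 2 intramolecular Diels–Alder reaction (toluene, 80–110 °C), now with an acetyl-activated alkene and the same tether-controlled geometry, gives 15 directly.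

Step 12. Hydride may be delivered from the unhindered α face (poor facial selectivity if exchange of the C14 hydroxyl onto boron is slow), giving the axial 8β-alcohol. The fallback makes that epimer on purpose and inverts it during esterification. It sets out from 20 and returns at 28. Compound 20 is acetylated at its only hydroxyl (Ac2O, pyridine) to keto acetate F4. LiBH(sBu)3 (THF, −78 °C) attacks from the α face, away from the axial C14 group, to give the 8β-alcohol F5. MeI and then NaHCO3 give, via methiodide F6, the methylene lactone F7. Mitsunobu esterification of F7 with acid 27 (PPh3, DIAD, toluene, 0 °C) inverts C8 and gives 28.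

Step 7. Methyllithium may over-add or attack the tert-butyl ester or silicon, or the lactol may stay closed in step 8. The fallback transfers the acyl group through a Weinreb amide. It sets out from 13 and returns at 15. Me(MeO)NH·HCl with iPrMgCl (THF, −20 °C) opens the lactone to the hydroxy amide F8. TBSCl and imidazole give the silyl ether F9. MeMgBr (THF, 0 °C) then gives methyl ketone 15.

**Further compounds**
F1 | step 6 | 4-[(1R)-2-bromo-1-hydroxyethyl]-2-methyl-2,5-dihydrofuran-2-ol | BrC[C@H](O)C1=CC(C)(O)OC1
F2 | step 6 | (3E,5R)-6-bromo-4-{[(tert-butyldimethylsilyl)oxy]methyl}-5-hydroxyhex-3-en-2-one (acetyl cis to CH2OTBS) | CC(=O)/C=C(\CO[Si](C)(C)C(C)(C)C)[C@@H](O)CBr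
F3 | step 6 | diisopropylsilyl acetal joining O8 of the diene to O5 of F2 | C=C(O[Si](C(C)C)(C(C)C)O[C@@H](CBr)C(/CO[Si](C)(C)C(C)(C)C)=C/C(C)=O)/C(CC(=O)OC(C)(C)C)=C/O[Si](C)(C)C(C)(C)C
F4 | step 12 | 14-acetoxy-13-(dimethylamino)-8-oxoelema-1,3-dien-12,6α-olide | C=C[C@]1(COC(C)=O)CC(=O)[C@H]2C(CN(C)C)C(=O)O[C@@H]2[C@H]1C(C)=C
F5 | step 12 | 14-acetoxy-13-(dimethylamino)-8β-hydroxyelema-1,3-dien-12,6α-olide | C=C[C@]1(COC(C)=O)C[C@@H](O)[C@H]2C(CN(C)C)C(=O)O[C@@H]2[C@H]1C(C)=C
F6 | step 12 | methiodide of F5 | C=C[C@]1(COC(C)=O)C[C@@H](O)[C@H]2C(C[N+](C)(C)C)C(=O)O[C@@H]2[C@H]1C(C)=C.[I-]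
F7 | step 12 | 14-acetoxy-8β-hydroxyelema-1,3,11(13)-trien-12,6α-olide | C=C[C@]1(COC(C)=O)C[C@@H](O)[C@H]2C(=C)C(=O)O[C@@H]2[C@H]1C(C)=C
F8 | step 7 | bridged 5β-(N-methoxy-N-methylcarbamoyl) compound with 10β-CH2OH | BrC[C@@H]1O[Si](C(C)C)(C(C)C)OC2=C(CC(=O)OC(C)(C)C)[C@H](O[Si](C)(C)C(C)(C)C)[C@@H](C(=O)N(C)OC)[C@@]1(CO)C2
F9 | step 7 | C14 TBS ether of F8 | BrC[C@@H]1O[Si](C(C)C)(C(C)C)OC2=C(CC(=O)OC(C)(C)C)[C@H](O[Si](C)(C)C(C)(C)C)[C@@H](C(=O)N(C)OC)[C@@]1(CO[Si](C)(C)C(C)(C)C)C2
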